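**Strategy.** With the side chain numbered from the quinone-bearing CH2 (C1'), the target is cut at C12'–C13' and at C1'–C2'. The piece that remains is the saturated C6'–C12' segment, in which the stereogenic CHMe carbons C7' and C11' are separated by the C8'–C10' trimethylene, so it can be grown carbon by carbon from a C–B bond. One assembly-line operation homologates the primary boronic ester PMBO–C4'H2–C5'H2–C6'H2–Bpin six times (CHMe, CH2, CH2, CH2, CHMe, CH2). This forms C6'–C7' through C11'–C12' and both methyl stereocentres under reagent control. No ring is formed, and the naphthoquinone bicycle is attached intact at the end.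

Key step: step 5

Remark: the side chain is numbered C1'–C36' from the quinone CH2; the target is read as (7'R,11'S,31'S) with E alkenes at C2', C14', C18', C22' and C26', and CIP descriptors of intermediates change with the end groups although no centre is inverted once set.

**Step 1**
Reactants: 1 allyl alcohol
Product: 2 allyl 4-methoxybenzyl ether
Conditions: NaH, PMBCl, Bu4NI (cat.), THF, 0 °C → rt
Reagents that add atoms: 4-methoxybenzyl chloride, COc1ccc(CCl)cc1
Why: Williamson etherification of the primary alkoxide with the benzylic chloride, iodide catalysis speeding the SN2 displacement.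

**Step 2**
Reactants: 2 allyl 4-methoxybenzyl ether
Product: 3 2-[3-(4-methoxybenzyloxy)propyl]-4,4,5,5-tetramethyl-1,3,2-dioxaborolane
Conditions: HBpin, [Ir(cod)Cl]2 (1.5 mol %), dppm (3 mol %), CH2Cl2, rt
Reagents that add atoms: pinacolborane, CC1(C)OBOC1(C)C
Why: Iridium-catalysed hydroboration of a monosubstituted alkene with pinacolborane should place boron on the terminal carbon (C6') with high anti-Markovnikov selectivity and without the β-alkoxide elimination or isomerisation that allylic ethers can show under rhodium catalysis.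

**Step 3**
Reactants: 4 2,4,6-triisopropylbenzoic acid
Product: 5 ethyl 2,4,6-triisopropylbenzoate
Conditions: EtI, K2CO3, DMF, 40 °C
Reagents that add atoms: iodoethane, CCI
Why: O-alkylation of the carboxylate (SN2 at iodoethane) sidesteps acyl substitution at the doubly ortho-shielded carbonyl, which Fischer esterification would find very slow.

**Step 4**
Reactants: 5 ethyl 2,4,6-triisopropylbenzoate
Product: 7 (R)-1-(tributylstannyl)ethyl 2,4,6-triisopropylbenzoate, via lithiated ester 6 (not isolated)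
Conditions: s-BuLi, (+)-sparteine, Et2O, −78 °C, 5 h; Bu3SnCl, −78 °C → rt
Reagents that add atoms: tributyltin chloride, CCCC[Sn](Cl)(CCCC)CCCC
Why: Sparteine-mediated asymmetric deprotonation α to oxygen, directed by the hindered benzoate carbonyl, should remove the pro-R proton with (+)-sparteine to give the configurationally stable (R)-organolithium 6, which Bu3SnCl traps with retention; (−)-sparteine would give the wrong enantiomer.

**Step 5**
Reactants: 3 2-[3-(4-methoxybenzyloxy)propyl]-4,4,5,5-tetramethyl-1,3,2-dioxaborolane; 7 (R)-1-(tributylstannyl)ethyl 2,4,6-triisopropylbenzoate (passes 1 and 5); 8 bromochloromethane (passes 2, 3, 4 and 6)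
Product: 14 2-[(2R,6R)-9-(4-methoxybenzyloxy)-2,6-dimethylnonyl]-4,4,5,5-tetramethyl-1,3,2-dioxaborolane, via C7' boronic ester 9 (not isolated), via C8' boronic ester 10 (not isolated), via C9' boronic ester 11 (not isolated), via C10' boronic ester 12 (not isolated), via C11' boronic ester 13 (not isolated)
Conditions: passes 1 and 5: 7 (1.3 equiv), n-BuLi (1.3 equiv), Et2O, −78 °C, 1 h; boronic ester in Et2O, −78 °C, 1 h; then rt → 35 °C. Passes 2, 3, 4 and 6: 8 (3 equiv), n-BuLi (2.5 equiv) added to the boronic ester, Et2O, −78 °C; then rt. Silica plug and solvent exchange between passes; chromatography of 14 only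
Reagents that add atoms: none
Why: Each pass is a lithiation–borylation (passes 1 and 5) or a Matteson chloromethyl homologation (passes 2, 3, 4 and 6): the carbenoid (6, regenerated from 7 by retentive tin–lithium exchange, or ClCH2Li made from 8 by bromine–lithium exchange in the presence of the boronic ester) adds to trigonal boron to give a tetracoordinate boronate, and on warming the alkyl group migrates from boron to carbon antiperiplanar to the departing triisopropylbenzoate or chloride, which regenerates a neutral pinacol boronic ester for the next pass. The closest known reaction type is the iterative assembly-line homologation of boronic esters with enantiopure α-lithioalkyl benzoates interleaved with chloromethyllithium insertions. No ring is closed. C7' and C11' are set by the configurationally stable (R)-carbenoid alone: borylation is retentive, the 1,2-shift is invertive at the carbenoid carbon and retentive at the migrating carbon, so each CHMe insertion gives the (S)-secondary boronic ester, which the following CH2 insertions carry unchanged to the (2R,6R) descriptors of 14. The selectivity needed is exactly one insertion per pass; it is secured by complete boronate formation at −78 °C with a small excess of carbenoid that decomposes before the migration temperature is reached, and by a substrate whose only other functional group is the inert PMB ether.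

**Step 6**
Reactants: 14 2-[(2R,6R)-9-(4-methoxybenzyloxy)-2,6-dimethylnonyl]-4,4,5,5-tetramethyl-1,3,2-dioxaborolane
Product: 15 (2S,6R)-9-(4-methoxybenzyloxy)-2,6-dimethylnonan-1-ol
Conditions: NaOH (2 M aq), H2O2 (30 %), THF, 0 °C → rt
Reagents that add atoms: hydrogen peroxide, OO
Why: Alkaline peroxide oxidation of the C–B bond proceeds by 1,2-migration of C12' from boron to oxygen, leaves the adjacent C11' centre untouched, and does not affect the PMB ether.

**Step 7**
Reactants: 15 (2S,6R)-9-(4-methoxybenzyloxy)-2,6-dimethylnonan-1-ol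
Product: 16 1-({[(4R,8S)-9-bromo-4,8-dimethylnonyl]oxy}methyl)-4-methoxybenzene
Conditions: CBr4, PPh3, CH2Cl2, 0 °C
Reagents that add atoms: carbon tetrabromide, BrC(Br)(Br)Br
Why: Appel bromination converts the primary alcohol by SN2 displacement of the oxyphosphonium at C12' under neutral conditions that leave the β-stereocentre and the PMB ether alone.

**Step 8**
Reactants: 17 geranylgeraniol
Product: 18 tert-butyldiphenyl{[(2E,6E,10E)-3,7,11,15-tetramethylhexadeca-2,6,10,14-tetraen-1-yl]oxy}silane
Conditions: TBDPSCl, imidazole, CH2Cl2, rt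
Reagents that add atoms: tert-butyl(chloro)diphenylsilane, CC(C)(C)[Si](Cl)(c1ccccc1)c1ccccc1
Why: Silylation of the primary allylic alcohol gives an ether that is inert to SeO2, to Grignard reagents and to copper catalysis, which an acetate would not be.

**Step 9**
Reactants: 18 tert-butyldiphenyl{[(2E,6E,10E)-3,7,11,15-tetramethylhexadeca-2,6,10,14-tetraen-1-yl]oxy}silane
Product: 19 (2E,6E,10E,14E)-16-[(tert-butyldiphenylsilyl)oxy]-2,6,10,14-tetramethylhexadeca-2,6,10,14-tetraen-1-ol
Conditions: SeO2 (10 mol %), t-BuOOH, salicylic acid (10 mol %), CH2Cl2, 0 °C → rt, stopped at partial conversion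
Reagents that add atoms: tert-butyl hydroperoxide, CC(C)(C)OO
Why: SeO2 allylic oxidation (ene reaction then [2,3]-sigmatropic shift, Riley-type with t-BuOOH as terminal oxidant) is selective for the E-methyl of the terminal isopropylidene, the most electron-rich and least hindered alkene, and gives the E-allylic alcohol; stopping short of full conversion should limit over-oxidation to the enal.

**Step 10**
Reactants: 19 (2E,6E,10E,14E)-16-[(tert-butyldiphenylsilyl)oxy]-2,6,10,14-tetramethylhexadeca-2,6,10,14-tetraen-1-ol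
Product: 20 {[(2E,6E,10E,14E)-16-bromo-3,7,11,15-tetramethylhexadeca-2,6,10,14-tetraen-1-yl]oxy}(tert-butyl)diphenylsilane
Conditions: CBr4, PPh3, CH2Cl2, −20 → 0 °C
Reagents that add atoms: carbon tetrabromide, BrC(Br)(Br)Br
Why: Appel bromination of the primary allylic alcohol at low temperature should proceed by direct SN2 displacement without allylic transposition or loss of the E geometry.

**Step 11**
Reactants: 21 (R)-citronellol
Product: 22 (R)-8-bromo-2,6-dimethyloct-2-ene ((R)-citronellyl bromide)
Conditions: CBr4, PPh3, CH2Cl2, 0 °C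
Reagents that add atoms: carbon tetrabromide, BrC(Br)(Br)Br
Why: Appel bromination of a primary alcohol; the C3 stereocentre is remote from the reacting carbon and the trisubstituted alkene is untouched.

**Step 12**
Reactants: 22 (R)-8-bromo-2,6-dimethyloct-2-ene; 20 {[(2E,6E,10E,14E)-16-bromo-3,7,11,15-tetramethylhexadeca-2,6,10,14-tetraen-1-yl]oxy}(tert-butyl)diphenylsilane
Product: 24 tert-butyl{[(2E,6E,10E,14E,19S)-3,7,11,15,19,23-hexamethyltetracosa-2,6,10,14,22-pentaen-1-yl]oxy}diphenylsilane, via citronellylmagnesium bromide 23 (not isolated)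
Conditions: 22, Mg, THF, 40 °C; then 23 (1.5 equiv) added to 20, Li2CuCl4 (5 mol %), THF, −78 → 0 °C
Reagents that add atoms: none
Why: Copper-catalysed Grignard cross-coupling (Kochi–Schlosser type) of a primary alkyl Grignard reagent with a primary allylic bromide should form C28'–C29' at the α-carbon with retention of the C26'=C27' E geometry when the cuprate is kept in the dialkyl regime (cold, Grignard in excess), and the C31' centre is carried in unchanged from (R)-citronellol.

**Step 13**
Reactants: 24 tert-butyl{[(2E,6E,10E,14E,19S)-3,7,11,15,19,23-hexamethyltetracosa-2,6,10,14,22-pentaen-1-yl]oxy}diphenylsilane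
Product: 25 (2E,6E,10E,14E,19S)-3,7,11,15,19,23-hexamethyltetracosa-2,6,10,14,22-pentaen-1-ol
Conditions: TBAF, THF, 0 °C → rt
Reagents that add atoms: none
Why: Fluoride-induced desilylation frees the allylic alcohol without touching the five alkenes.

**Step 14**
Reactants: 25 (2E,6E,10E,14E,19S)-3,7,11,15,19,23-hexamethyltetracosa-2,6,10,14,22-pentaen-1-ol
Product: 26 (2E,6E,10E,14E,19S)-1-chloro-3,7,11,15,19,23-hexamethyltetracosa-2,6,10,14,22-pentaene
Conditions: NCS, Me2S, CH2Cl2, −30 → 0 °C
Reagents that add atoms: N-chlorosuccinimide, ClN1C(=O)CCC1=O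
Why: Corey–Kim chlorination (displacement of the alkoxysulfonium by chloride) converts primary allylic alcohols to chlorides under cold, near-neutral conditions without allylic rearrangement or E/Z scrambling.

**Step 15**
Reactants: 16 1-({[(4R,8S)-9-bromo-4,8-dimethylnonyl]oxy}methyl)-4-methoxybenzene; 26 (2E,6E,10E,14E,19S)-1-chloro-3,7,11,15,19,23-hexamethyltetracosa-2,6,10,14,22-pentaene
Product: 28 1-methoxy-4-({[(4R,8S,11E,15E,19E,23E,28S)-4,8,12,16,20,24,28,32-octamethyltritriaconta-11,15,19,23,31-pentaen-1-yl]oxy}methyl)benzene, via Grignard reagent 27 (not isolated)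
Conditions: 16, Mg, THF, 45 °C; then 27 (1.3 equiv) added to 26, Li2CuCl4 (5 mol %), THF, −10 → 0 °C
Reagents that add atoms: none
Why: Copper-catalysed Grignard cross-coupling with a geranyl-type chloride should give the α (SN2) product at C13', since the γ-carbon C15' is fully substituted, with retention of the C14'=C15' geometry; C11' is β to magnesium and cannot epimerise.

**Step 16**
Reactants: 28 1-methoxy-4-({[(4R,8S,11E,15E,19E,23E,28S)-4,8,12,16,20,24,28,32-octamethyltritriaconta-11,15,19,23,31-pentaen-1-yl]oxy}methyl)benzene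
Product: 29 (4R,8S,11E,15E,19E,23E,28S)-4,8,12,16,20,24,28,32-octamethyltritriaconta-11,15,19,23,31-pentaen-1-ol
Conditions: DDQ, CH2Cl2/pH 7 phosphate buffer (10:1), 0 °C
Reagents that add atoms: none
Why: Oxidative cleavage of the electron-rich benzylic ether by DDQ (hydride abstraction, then hydrolysis of the oxocarbenium) is selective over isolated trisubstituted alkenes in buffered medium.

**Step 17**
Reactants: 29 (4R,8S,11E,15E,19E,23E,28S)-4,8,12,16,20,24,28,32-octamethyltritriaconta-11,15,19,23,31-pentaen-1-ol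
Product: 30 (6S,10E,14E,18E,22E,26S,30R)-33-bromo-2,6,10,14,18,22,26,30-octamethyltritriaconta-2,10,14,18,22-pentaene
Conditions: CBr4, PPh3, CH2Cl2, 0 °C
Reagents that add atoms: carbon tetrabromide, BrC(Br)(Br)Br
Why: Appel bromination of the primary alcohol under neutral conditions that the polyene tolerates.

**Step 18**
Reactants: 30 (6S,10E,14E,18E,22E,26S,30R)-33-bromo-2,6,10,14,18,22,26,30-octamethyltritriaconta-2,10,14,18,22-pentaene
Product: 31 (6R,10S,13E,17E,21E,25E,30S)-6,10,14,18,22,26,30,34-octamethylpentatriaconta-13,17,21,25,33-pentaen-1-yne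
Conditions: LiC≡CH·H2NCH2CH2NH2, DMSO/THF, 10 °C → rt
Reagents that add atoms: lithium acetylide (as its ethylenediamine complex), [Li]C#C
Why: SN2 alkylation of lithium acetylide by an unhindered primary bromide in dipolar aprotic solvent adds C3' and C2' as a terminal alkyne; the substrate offers the base no other acidic or electrophilic site.

**Step 19**
Reactants: 32 menadione (2-methylnaphthalene-1,4-dione)
Product: 33 2-(chloromethyl)-3-methylnaphthalene-1,4-dione
Conditions: (CH2O)n, HCl (g), AcOH, rt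
Reagents that add atoms: formaldehyde (as paraformaldehyde), C=O; hydrogen chloride, Cl
Why: Acid-mediated chloromethylation (Blanc-type) at the only unsubstituted quinonoid carbon of menadione gives the allylic-type chloride electrophile.

**Step 20**
Reactants: 31 (6R,10S,13E,17E,21E,25E,30S)-6,10,14,18,22,26,30,34-octamethylpentatriaconta-13,17,21,25,33-pentaen-1-yne; 33 2-(chloromethyl)-3-methylnaphthalene-1,4-dione
Product: 35 2-methyl-3-[(2E,7R,11S,14E,18E,22E,26E,31S)-3,7,11,15,19,23,27,31,35-nonamethylhexatriaconta-2,14,18,22,26,34-hexaen-1-yl]naphthalene-1,4-dione (target), via alkenylalane 34 (not isolated)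
Conditions: Me3Al (2 equiv), Cp2ZrCl2 (0.25 equiv), ClCH2CH2Cl, 0 °C → rt; volatiles and excess Me3Al removed in vacuo; then 33, NiCl2(PPh3)2 (5 mol %) reduced with n-BuLi (10 mol %) to zerovalent nickel, THF, 0 °C → rt
Reagents that add atoms: trimethylaluminium, C[Al](C)C
Why: Zirconium-catalysed methylalumination of the terminal alkyne (Negishi carboalumination) is syn and places methyl on C3' and aluminium on C2', fixing the C2'=C3' E geometry, and nickel-catalysed cross-coupling of the alkenylalane with the chloromethylquinone forms C1'–C2' with retention; isolated trisubstituted alkenes are inert to both.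

**Compound list**

1 | allyl alcohol | C=CCO | starting material
2 | allyl 4-methoxybenzyl ether | C=CCOCc1ccc(OC)cc1 | intermediate
3 | 2-[3-(4-methoxybenzyloxy)propyl]-4,4,5,5-tetramethyl-1,3,2-dioxaborolane | COc1ccc(COCCCB2OC(C)(C)C(C)(C)O2)cc1 | intermediate
4 | 2,4,6-triisopropylbenzoic acid | CC(C)c1cc(C(C)C)c(C(=O)O)c(C(C)C)c1 | starting material
5 | ethyl 2,4,6-triisopropylbenzoate | CCOC(=O)c1c(C(C)C)cc(C(C)C)cc1C(C)C | intermediate
6 | (R)-1-lithioethyl 2,4,6-triisopropylbenzoate (as its (+)-sparteine complex in step 4) | C[C@H](OC(=O)c1c(C(C)C)cc(C(C)C)cc1C(C)C)[Li] | intermediate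
7 | (R)-1-(tributylstannyl)ethyl 2,4,6-triisopropylbenzoate | C[C@H](OC(=O)c1c(C(C)C)cc(C(C)C)cc1C(C)C)[Sn](CCCC)(CCCC)CCCC | intermediate
8 | bromochloromethane | ClCBr | starting material
9 | 2-[(2S)-5-(4-methoxybenzyloxy)pentan-2-yl]-4,4,5,5-tetramethyl-1,3,2-dioxaborolane (boron on C7') | CC1(C)OB([C@@H](C)CCCOCc2ccc(OC)cc2)OC1(C)C | intermediate
10 | 2-[(2R)-5-(4-methoxybenzyloxy)-2-methylpentyl]-4,4,5,5-tetramethyl-1,3,2-dioxaborolane (boron on C8') | CC1(C)OB(C[C@@H](C)CCCOCc2ccc(OC)cc2)OC1(C)C | intermediate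
11 | 2-[(3R)-6-(4-methoxybenzyloxy)-3-methylhexyl]-4,4,5,5-tetramethyl-1,3,2-dioxaborolane (boron on C9') | CC1(C)OB(CC[C@@H](C)CCCOCc2ccc(OC)cc2)OC1(C)C | intermediate
12 | 2-[(4R)-7-(4-methoxybenzyloxy)-4-methylheptyl]-4,4,5,5-tetramethyl-1,3,2-dioxaborolane (boron on C10') | CC1(C)OB(CCC[C@@H](C)CCCOCc2ccc(OC)cc2)OC1(C)C | intermediate
13 | 2-[(2S,6R)-9-(4-methoxybenzyloxy)-6-methylnonan-2-yl]-4,4,5,5-tetramethyl-1,3,2-dioxaborolane (boron on C11') | CC1(C)OB([C@@H](C)CCC[C@@H](C)CCCOCc2ccc(OC)cc2)OC1(C)C | intermediate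
14 | 2-[(2R,6R)-9-(4-methoxybenzyloxy)-2,6-dimethylnonyl]-4,4,5,5-tetramethyl-1,3,2-dioxaborolane (boron on C12') | CC1(C)OB(C[C@@H](C)CCC[C@@H](C)CCCOCc2ccc(OC)cc2)OC1(C)C | intermediate
15 | (2S,6R)-9-(4-methoxybenzyloxy)-2,6-dimethylnonan-1-ol | OC[C@@H](C)CCC[C@@H](C)CCCOCc1ccc(OC)cc1 | intermediate
16 | 1-({[(4R,8S)-9-bromo-4,8-dimethylnonyl]oxy}methyl)-4-methoxybenzene | BrC[C@@H](C)CCC[C@@H](C)CCCOCc1ccc(OC)cc1 | intermediate
17 | geranylgeraniol | CC(C)=CCC/C(C)=C/CC/C(C)=C/CC/C(C)=C/CO | starting material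
18 | tert-butyldiphenyl{[(2E,6E,10E)-3,7,11,15-tetramethylhexadeca-2,6,10,14-tetraen-1-yl]oxy}silane | CC(C)=CCC/C(C)=C/CC/C(C)=C/CC/C(C)=C/CO[Si](c1ccccc1)(c1ccccc1)C(C)(C)C | intermediate
19 | (2E,6E,10E,14E)-16-[(tert-butyldiphenylsilyl)oxy]-2,6,10,14-tetramethylhexadeca-2,6,10,14-tetraen-1-ol | OC/C(C)=C/CC/C(C)=C/CC/C(C)=C/CC/C(C)=C/CO[Si](c1ccccc1)(c1ccccc1)C(C)(C)C | intermediate
20 | {[(2E,6E,10E,14E)-16-bromo-3,7,11,15-tetramethylhexadeca-2,6,10,14-tetraen-1-yl]oxy}(tert-butyl)diphenylsilane | BrC/C(C)=C/CC/C(C)=C/CC/C(C)=C/CC/C(C)=C/CO[Si](c1ccccc1)(c1ccccc1)C(C)(C)C | intermediate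
21 | (R)-citronellol | CC(C)=CCC[C@@H](C)CCO | starting material
22 | (R)-8-bromo-2,6-dimethyloct-2-ene | CC(C)=CCC[C@@H](C)CCBr | intermediate
23 | [(R)-3,7-dimethyloct-6-en-1-yl]magnesium bromide | CC(C)=CCC[C@@H](C)CC[Mg]Br | intermediate
24 | tert-butyl{[(2E,6E,10E,14E,19S)-3,7,11,15,19,23-hexamethyltetracosa-2,6,10,14,22-pentaen-1-yl]oxy}diphenylsilane | CC(C)=CCC[C@@H](C)CCC/C(C)=C/CC/C(C)=C/CC/C(C)=C/CC/C(C)=C/CO[Si](c1ccccc1)(c1ccccc1)C(C)(C)C | intermediate
25 | (2E,6E,10E,14E,19S)-3,7,11,15,19,23-hexamethyltetracosa-2,6,10,14,22-pentaen-1-ol | CC(C)=CCC[C@@H](C)CCC/C(C)=C/CC/C(C)=C/CC/C(C)=C/CC/C(C)=C/CO | intermediate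
26 | (2E,6E,10E,14E,19S)-1-chloro-3,7,11,15,19,23-hexamethyltetracosa-2,6,10,14,22-pentaene | CC(C)=CCC[C@@H](C)CCC/C(C)=C/CC/C(C)=C/CC/C(C)=C/CC/C(C)=C/CCl | intermediate
27 | [(2S,6R)-9-(4-methoxybenzyloxy)-2,6-dimethylnonyl]magnesium bromide | Br[Mg]C[C@@H](C)CCC[C@@H](C)CCCOCc1ccc(OC)cc1 | intermediate
28 | 1-methoxy-4-({[(4R,8S,11E,15E,19E,23E,28S)-4,8,12,16,20,24,28,32-octamethyltritriaconta-11,15,19,23,31-pentaen-1-yl]oxy}methyl)benzene | CC(C)=CCC[C@@H](C)CCC/C(C)=C/CC/C(C)=C/CC/C(C)=C/CC/C(C)=C/CC[C@@H](C)CCC[C@@H](C)CCCOCc1ccc(OC)cc1 | intermediate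
29 | (4R,8S,11E,15E,19E,23E,28S)-4,8,12,16,20,24,28,32-octamethyltritriaconta-11,15,19,23,31-pentaen-1-ol | CC(C)=CCC[C@@H](C)CCC/C(C)=C/CC/C(C)=C/CC/C(C)=C/CC/C(C)=C/CC[C@@H](C)CCC[C@@H](C)CCCO | intermediate
30 | (6S,10E,14E,18E,22E,26S,30R)-33-bromo-2,6,10,14,18,22,26,30-octamethyltritriaconta-2,10,14,18,22-pentaene | CC(C)=CCC[C@@H](C)CCC/C(C)=C/CC/C(C)=C/CC/C(C)=C/CC/C(C)=C/CC[C@@H](C)CCC[C@@H](C)CCCBr | intermediate
31 | (6R,10S,13E,17E,21E,25E,30S)-6,10,14,18,22,26,30,34-octamethylpentatriaconta-13,17,21,25,33-pentaen-1-yne | CC(C)=CCC[C@@H](C)CCC/C(C)=C/CC/C(C)=C/CC/C(C)=C/CC/C(C)=C/CC[C@@H](C)CCC[C@@H](C)CCCC#C | intermediate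
32 | menadione (2-methylnaphthalene-1,4-dione) | CC1=CC(=O)c2ccccc2C1=O | starting material
33 | 2-(chloromethyl)-3-methylnaphthalene-1,4-dione | CC1=C(CCl)C(=O)c2ccccc2C1=O | intermediate
34 | dimethyl[(1E,6R,10S,13E,17E,21E,25E,30S)-2,6,10,14,18,22,26,30,34-nonamethylpentatriaconta-1,13,17,21,25,33-hexaen-1-yl]alumane | CC(C)=CCC[C@@H](C)CCC/C(C)=C/CC/C(C)=C/CC/C(C)=C/CC/C(C)=C/CC[C@@H](C)CCC[C@@H](C)CCC/C(C)=C/[Al](C)C | intermediate
35 | 2-methyl-3-[(2E,7R,11S,14E,18E,22E,26E,31S)-3,7,11,15,19,23,27,31,35-nonamethylhexatriaconta-2,14,18,22,26,34-hexaen-1-yl]naphthalene-1,4-dione | CC(C)=CCC[C@@H](C)CCC/C(C)=C/CC/C(C)=C/CC/C(C)=C/CC/C(C)=C/CC[C@@H](C)CCC[C@@H](C)CCC/C(C)=C/CC1=C(C)C(=O)c2ccccc2C1=O | target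

**Totals**

Total step count: 20. Longest linear sequence: 11 steps (geranylgeraniol 17 to target 35 through steps 8, 9, 10, 12, 13, 14, 15, 16, 17, 18 and 20).

**Steps most likely to fail**

Step 5. Incomplete boronate formation or premature migration in any one pass would leave chain-length homologues that co-elute with the product, and any shortfall in the enantiopurity of the carbenoid would surface as diastereomers that cannot be separated. The fallback abandons boron homologation for the chiral pool. It draws on no compound of the route and rejoins it at 15. Commercial (S)-citronellol F1 is converted with TsCl and pyridine into (S)-citronellyl tosylate F2. Commercial (R)-3-bromo-2-methylpropan-1-ol F3 is silylated (TBDPSCl, imidazole) to (R)-(3-bromo-2-methylpropoxy)(tert-butyl)diphenylsilane F4. The Grignard reagent [(R)-3-(tert-butyldiphenylsilyloxy)-2-methylpropyl]magnesium bromide F5 (Mg, THF) is coupled with F2 under Li2CuCl4 catalysis to form C9'–C10' and give tert-butyldiphenyl{[(2S,6R)-2,6,10-trimethylundec-9-en-1-yl]oxy}silane F6. Both methyl centres come directly from the two building blocks. Ozonolysis with NaBH4 work-up should give (4R,8S)-9-[(tert-butyldiphenylsilyl)oxy]-4,8-dimethylnonan-1-ol F7. 4-Methoxybenzyl trichloroacetimidate with catalytic camphorsulfonic acid should give tert-butyl{[(2S,6R)-9-(4-methoxybenzyloxy)-2,6-dimethylnonyl]oxy}diphenylsilane F8, and TBAF in THF should then deliver 15.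

Step 12. Attack of the organocopper intermediate at the γ-carbon (C26') of the 2-methylallyl bromide, or scrambling of the C26'=C27' geometry through an allylcopper species, would give branched or Z isomers that are hard to remove. The fallback replaces the copper coupling by alkylation of a sulfone-stabilised carbanion. It sets out from 22 and 20 and returns at 24. Bromide 22 with PhSO2Na in DMF should give {[(R)-3,7-dimethyloct-6-en-1-yl]sulfonyl}benzene F9. n-BuLi in THF at −78 °C gives the α-lithio sulfone F10, which should displace the bromide of 20 by direct SN2 attack to give the C29' phenylsulfonyl derivative of 24, F11, as a mixture of epimers at the sulfonyl carbon. Reductive desulfonylation with Na(Hg) and Na2HPO4 in MeOH/THF at −20 °C should then give 24.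

Step 20. Electron transfer from low-valent nickel or from the alane to the quinone, or carbonyl methylation by residual Me3Al, could consume 33 faster than C–C coupling. The fallback moves the quinone into a protected oxidation state. It sets out from alkyne 31 and returns at the target 35. Commercial 1,4-dimethoxy-2-methylnaphthalene F12 is chloromethylated ((CH2O)n, HCl, AcOH) to 2-(chloromethyl)-1,4-dimethoxy-3-methylnaphthalene F13. The alkenylalane 34, made from 31 as in step 20, is coupled with F13 under the same zerovalent nickel catalysis to give the 1,4-dimethoxynaphthalene analogue of the target, F14. Oxidative demethylation with (NH4)2Ce(NO3)6 in MeCN/H2O at 0 °C should then give 35.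

**Further compounds**

F1 | step 5 | (S)-citronellol (bought) | CC(C)=CCC[C@H](C)CCO
F2 | step 5 | (S)-3,7-dimethyloct-6-en-1-yl 4-methylbenzenesulfonate | CC(C)=CCC[C@H](C)CCOS(=O)(=O)c1ccc(C)cc1
F3 | step 5 | (R)-3-bromo-2-methylpropan-1-ol (bought) | OC[C@@H](C)CBr
F4 | step 5 | (R)-(3-bromo-2-methylpropoxy)(tert-butyl)diphenylsilane | BrC[C@H](C)CO[Si](c1ccccc1)(c1ccccc1)C(C)(C)C
F5 | step 5 | [(R)-3-(tert-butyldiphenylsilyloxy)-2-methylpropyl]magnesium bromide | Br[Mg]C[C@H](C)CO[Si](c1ccccc1)(c1ccccc1)C(C)(C)C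
F6 | step 5 | tert-butyldiphenyl{[(2S,6R)-2,6,10-trimethylundec-9-en-1-yl]oxy}silane | CC(C)(C)[Si](OC[C@@H](C)CCC[C@@H](C)CCC=C(C)C)(c1ccccc1)c1ccccc1
F7 | step 5 | (4R,8S)-9-[(tert-butyldiphenylsilyl)oxy]-4,8-dimethylnonan-1-ol | CC(C)(C)[Si](OC[C@@H](C)CCC[C@@H](C)CCCO)(c1ccccc1)c1ccccc1
F8 | step 5 | tert-butyl{[(2S,6R)-9-(4-methoxybenzyloxy)-2,6-dimethylnonyl]oxy}diphenylsilane | CC(C)(C)[Si](OC[C@@H](C)CCC[C@@H](C)CCCOCc1ccc(OC)cc1)(c1ccccc1)c1ccccc1
F9 | step 12 | {[(R)-3,7-dimethyloct-6-en-1-yl]sulfonyl}benzene | CC(C)=CCC[C@@H](C)CCS(=O)(=O)c1ccccc1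
F10 | step 12 | α-lithio derivative of F9 | CC(C)=CCC[C@@H](C)CC([Li])S(=O)(=O)c1ccccc1
F11 | step 12 | tert-butyl{[(2E,6E,10E,14E,19R)-3,7,11,15,19,23-hexamethyl-17-(phenylsulfonyl)tetracosa-2,6,10,14,22-pentaen-1-yl]oxy}diphenylsilane (epimers at C17) | CC(C)=CCC[C@@H](C)CC(C/C(C)=C/CC/C(C)=C/CC/C(C)=C/CC/C(C)=C/CO[Si](c1ccccc1)(c1ccccc1)C(C)(C)C)S(=O)(=O)c1ccccc1
F12 | step 20 | 1,4-dimethoxy-2-methylnaphthalene (bought) | COc1cc(C)c(OC)c2ccccc12
F13 | step 20 | 2-(chloromethyl)-1,4-dimethoxy-3-methylnaphthalene | COc1c(C)c(CCl)c(OC)c2ccccc12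
F14 | step 20 | 1,4-dimethoxy-2-methyl-3-[(2E,7R,11S,14E,18E,22E,26E,31S)-3,7,11,15,19,23,27,31,35-nonamethylhexatriaconta-2,14,18,22,26,34-hexaen-1-yl]naphthalene | CC(C)=CCC[C@@H](C)CCC/C(C)=C/CC/C(C)=C/CC/C(C)=C/CC/C(C)=C/CC[C@@H](C)CCC[C@@H](C)CCC/C(C)=C/Cc1c(C)c(OC)c2ccccc2c1OC
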